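## Retrosynthetic overview

1. Target 39 is 6-O-acetylated ent-labda-13(16),14-diene-6,8,18-triol. Late operations: C12–C13 by coupling iodide 34 with 2-butadienylmagnesium chloride 36, H5 and equatorial O6 by hydroboration of a C5=C6 alkene, C18 by hydroxymethylation at C4, then removal of O3.
2. The strategy rests on ring A (C1–C2–C3–C4–C5–C10). Its two methyl-bearing carbons C4 and C10 flank C5, the carbon that carries C6 of ring B. With an oxygen placed on C3, ring A is a 3-alkyl-2,4-dimethylphenol whose para carbon is the quaternary C10.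
3. Key disconnection: C9–C10 and C8–O. Two-electron oxidation of phenol 18 makes C10 electrophilic, the E C8=C9 alkene closes ring B, and water ends on C8. Ring A is present from the start as the arene; ring B forms in step 12.
4. C6, the only stereocentre of 18, comes from an asymmetric propargylation and steers C10, C9 and C8. An axial γ-siloxy group would not survive electron transfer to the enone, so its loss is used to make the C3–C6 dienolate. O6 is put back on the opposite face by the hydroboration.
5. Phenol 18 derives from 2,6-dimethylbenzoic acid 1 (arene, C19, C20, C6), allenylboronate 9 (C7–C9), AlMe3 (C17) and ethylene oxide 13 (C11, C12).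

Key step: step 12

Conventions: labdane numbering is used from compound 10 on. TBS = tert-butyldimethylsilyl, TES = triethylsilyl, Piv = pivaloyl, TRIP = 3,3'-bis(2,4,6-triisopropylphenyl)-1,1'-binaphthyl-2,2'-diyl hydrogen phosphate.

Assumption: (S)-TRIP is taken to give the (S)-carbinol, since the (R)-acid gives (R)-carbinols from simple benzaldehydes. If the hindered aldehyde 8 responds in the opposite sense, the (R)-acid is used.

## Route

Step 1
Reactants: 1 2,6-dimethylbenzoic acid
Product: 2 2,6-dimethyl-3-nitrobenzoic acid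
Conditions: HNO3, H2SO4, 0 °C
Reagents that add atoms: nitric acid, O[N+](=O)[O-]
Why: Electrophilic aromatic nitration should go to C3, which is ortho to one methyl, para to the other and meta to the carboxyl group, so all three directors agree.

Step 2
Reactants: 2 2,6-dimethyl-3-nitrobenzoic acid
Product: 3 3-amino-2,6-dimethylbenzoic acid
Conditions: H2 (1 atm), Pd/C, MeOH, rt
Reagents that add atoms: none
Why: Catalytic hydrogenation of an aryl nitro group leaves the acid and the ring untouched.

Step 3
Reactants: 3 3-amino-2,6-dimethylbenzoic acid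
Product: 5 3-hydroxy-2,6-dimethylbenzoic acid, via diazonium salt 4 (not isolated)
Conditions: NaNO2, aq H2SO4, 0 °C; then aq H2SO4, reflux
Reagents that add atoms: water, O (phenolic oxygen); sodium nitrite, [Na+].[O-]N=O (second nitrogen of 4 only)
Why: Diazotization followed by thermal hydrolysis of the diazonium salt is the standard way from an aniline to a phenol.

Step 4
Reactants: 5 3-hydroxy-2,6-dimethylbenzoic acid
Product: 6 3-(hydroxymethyl)-2,4-dimethylphenol
Conditions: LiAlH4, THF, 0 °C to reflux; aqueous work-up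
Reagents that add atoms: none
Why: LiAlH4 reduces even di-ortho-substituted benzoic acids to benzyl alcohols, and the phenoxide is inert.

Step 5
Reactants: 6 3-(hydroxymethyl)-2,4-dimethylphenol
Product: 7 3-hydroxy-2,6-dimethylbenzaldehyde
Conditions: MnO2, EtOAc, rt
Reagents that add atoms: none
Why: MnO2 oxidises benzylic alcohols selectively, and the meta hydroxyl cannot open a quinone methide pathway.

Step 6
Reactants: 7 3-hydroxy-2,6-dimethylbenzaldehyde
Product: 8 3-(tert-butyldimethylsilyloxy)-2,6-dimethylbenzaldehyde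
Conditions: TBSCl, imidazole, DMF, rt
Reagents that add atoms: tert-butyldimethylsilyl chloride, CC(C)(C)[Si](C)(C)Cl
Why: Imidazole-promoted silylation masks the phenol for the boron, aluminium and lithium reagents that follow.

Step 7
Reactants: 8 3-(tert-butyldimethylsilyloxy)-2,6-dimethylbenzaldehyde; 9 allenylboronic acid pinacol ester
Product: 11 (S)-1-[3-(tert-butyldimethylsilyloxy)-2,6-dimethylphenyl]but-3-yn-1-ol, via O-boryl ether 10 (not isolated)
Conditions: 9 (1.5 equiv), (S)-TRIP (10 mol %), 4 Å MS, toluene, −20 °C; aq NaHCO3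
Reagents that add atoms: none
Why: Chiral-phosphoric-acid-catalysed allenylboration runs through a closed six-membered transition state, so only the homopropargylic alcohol should form, and the catalyst pocket leaves one aldehyde face open and sets C6 as S.

Step 8
Reactants: 11 (S)-homopropargylic alcohol
Product: 12 (S)-bis-TBS ether of 11
Conditions: TBSOTf, 2,6-lutidine, CH2Cl2, 0 °C
Reagents that add atoms: tert-butyldimethylsilyl triflate, CC(C)(C)[Si](C)(C)OS(=O)(=O)C(F)(F)F
Why: The silyl triflate is reactive enough for a carbinol flanked by a 2,6-dimethylaryl group, and the C–O bond at C6 is not touched.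

Step 9
Reactants: 12 (S)-bis-TBS alkyne; 13 ethylene oxide
Product: 16 (3E,6S)-6-(tert-butyldimethylsilyloxy)-6-[3-(tert-butyldimethylsilyloxy)-2,6-dimethylphenyl]-4-methylhex-3-en-1-ol, via alkenylalane 14 (not isolated), via lithium alanate 15 (not isolated)
Conditions: AlMe3, Cp2ZrCl2 (25 mol %), CH2Cl2, 0 °C to rt; concentrate; n-BuLi, THF/hexane, −78 °C; 13 (THF solution), −78 to 0 °C; aqueous work-up
Reagents that add atoms: trimethylaluminium, C[Al](C)C (C17; AlMe2 in 14 and 15); n-butyllithium, [Li]CCCC (butyl and lithium of 15 only)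
Why: Negishi zirconium-catalysed carboalumination adds methyl and aluminium syn with aluminium on the terminal carbon, and the derived ate complex opens ethylene oxide with retention, so the E trisubstituted alkene is fixed.

Step 10
Reactants: 16 (3E,6S)-homoallylic alcohol
Product: 17 pivalate of 16
Conditions: PivCl, pyridine, DMAP (cat.), CH2Cl2, 0 °C to rt
Reagents that add atoms: pivaloyl chloride, CC(C)(C)C(=O)Cl
Why: Acylation gives an O12 that is not nucleophilic, whereas a free or ether oxygen would close a tetrahydrofuran onto the C8 cation in step 12.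

Step 11
Reactants: 17 bis-TBS pivalate
Product: 18 (3E,6S)-6-(tert-butyldimethylsilyloxy)-6-(3-hydroxy-2,6-dimethylphenyl)-4-methylhex-3-en-1-yl pivalate
Conditions: KHF2, MeOH, rt
Reagents that add atoms: none
Why: Bifluoride cleaves aryl silyl ethers much faster than hindered secondary alkyl silyl ethers because phenoxide is the better leaving group, and the pivalate is inert.

Step 12
Reactants: 18 phenol
Product: 21 cross-conjugated dienone alcohol (6S,8S,9S,10S), via phenoxenium ion 19 (not isolated), via C8 cation 20 (not isolated)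
Conditions: PhI(OAc)2 (1.1 equiv), (CF3)2CHOH/H2O, 0 °C
Reagents that add atoms: water, O
Why: Ligand exchange at trivalent iodine and loss of PhI and acetate give phenoxenium ion 19, C9 of the alkene adds to its para carbon C10, the charge passes to tertiary C8 (20), and water adds there. The closest known reaction type is the PhI(OAc)2-mediated dearomatization of 4-alkylphenols in fluorinated alcohols with a tethered alkene as nucleophile, that is, a cation–olefin cyclization started by an oxidised arene. Ring B (C5–C6–C7–C8–C9–C10) closes 6-endo-trig with respect to the alkene through a chair. C10 is set by C6, because allylic 1,3-strain with the C4 methyl keeps H6 in the ring plane and the silyl ether perpendicular to it, so C7 and C9 reach C10 only from the face opposite O6 and C20 ends syn to O6; C9 follows from the E geometry in the chair (C11 equatorial, H9 anti to C20); C8 follows from anti addition, the axial face being closed by C20 and the silyl ether, so the hydroxyl is equatorial and C17 axial. The step needs attack at C10 rather than at the equally distant ortho carbon C4, ring closure ahead of direct attack of water on 19, and capture of 20 ahead of proton loss. Working in that direction are the larger positive charge at the para position, the iodine-bearing oxygen next to C4, the more stable cross-conjugated product, the buttressed C4 methyl that turns the chain towards C10, the six-membered tether, the weakly nucleophilic medium and the non-nucleophilic pivalate oxygen.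

Step 13
Reactants: 21 dienone alcohol
Product: 22 8-O-TES dienone
Conditions: TESOTf, 2,6-lutidine, CH2Cl2, −78 to 0 °C
Reagents that add atoms: triethylsilyl triflate, CC[Si](CC)(CC)OS(=O)(=O)C(F)(F)F
Why: The silyl triflate reaches the tertiary hydroxyl, the dienone has no α-hydrogen to form an enol silane, and masking O8 removes a proton source for step 15 and an internal nucleophile towards C12 in steps 21 and 23.

Step 14
Reactants: 22 8-O-TES dienone
Product: 23 4-en-3-one (C1–C2 saturated)
Conditions: H2 (1 atm), RhCl(PPh3)3 (10 mol %), benzene/EtOH, rt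
Reagents that add atoms: none
Why: In a Wilkinson hydrogenation the bulky rhodium hydride binds only the disubstituted C1=C2 bond and leaves the tetrasubstituted C4=C5 bond, as in the known conversion of steroidal 1,4-dien-3-ones into 4-en-3-ones.

Step 15
Reactants: 23 4-en-3-one
Product: 25 (4S)-4-hydroxymethyl-4-methyl-5-en-3-one, via lithium dienolate 24 (not isolated)
Conditions: Li (2.1 equiv, to a just persistent blue), NH3/THF, −78 °C; NH3 evaporated; CH2O (g, from cracked paraformaldehyde), THF, −78 °C; aq NH4Cl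
Reagents that add atoms: formaldehyde, C=O (C18 and O18); lithium, [Li] (in 24 only)
Why: Proposed new method: electron transfer to the enone gives a radical anion whose π system overlaps with the axial C6–O bond, so silanolate is expelled instead of C5 being protonated, a second electron turns the dienyl radical into the regiodefined lithium 3,5-dienolate 24 (which accepts no further electrons, so limiting lithium should spare the pivalate), and monomeric formaldehyde adds at the α-carbon C4 from the face opposite the axial C10 methyl, placing C18 anti to C20; the closest known reaction types are the Stork reductive alkylation and hydroxymethylation of enones with Li/NH3 and the dissolving-metal cleavage of α-oxygenated ketones, of which this is the vinylogous tandem form.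

Step 16
Reactants: 25 hydroxymethyl ketone
Product: 26 18-O-TBS ketone
Conditions: TBSCl, imidazole, DMF, rt
Reagents that add atoms: tert-butyldimethylsilyl chloride, CC(C)(C)[Si](C)(C)Cl
Why: Silylation of the primary neopentyl alcohol blocks retro-aldol loss of formaldehyde and later distinguishes O18 from O6.

Step 17
Reactants: 26 18-O-TBS ketone
Product: 27 C3 tosylhydrazone
Conditions: TsNHNH2, EtOH, 70 °C
Reagents that add atoms: p-toluenesulfonyl hydrazide, Cc1ccc(cc1)S(=O)(=O)NN
Why: Hydrazone condensation is known to work on 3-ketones next to a quaternary C4, and C3 is the only carbonyl that can condense.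

Step 18
Reactants: 27 tosylhydrazone
Product: 30 3-deoxy-5-ene (4S,8S,9S,10S), via tosylhydrazine 28 (not isolated), via diazene 29 (not isolated)
Conditions: catecholborane, CHCl3, −10 °C to rt; NaOAc·3H2O, reflux
Reagents that add atoms: none
Why: In the catecholborane variant of the Caglioti reduction, hydride adds to C=N, acetate induces loss of sulfinate, and the diazene releases N2 to leave CH2 at C3 under conditions that spare ester, silyl ethers and the unconjugated hindered alkene.

Step 19
Reactants: 30 3-deoxy-5-ene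
Product: 32 6-ol (4S,5S,6R,8S,9S,10R), via alkylborane 31 (not isolated)
Conditions: BH3·THF, THF, 0 °C to rt; NaOH, H2O2, 0 °C to rt
Reagents that add atoms: hydrogen peroxide, OO (O6); borane, B (boron of 31 only)
Why: In the Brown hydroboration–oxidation boron goes to the less substituted C6 and hydrogen to C5 in a syn addition from the face opposite the axial methyls C17, C19 and C20, and oxidation with retention sets the trans ring fusion and the equatorial 6-hydroxyl, as known for 4,4-dimethyl-5-ene steroids.

Step 20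
Reactants: 32 6-ol
Product: 33 6,12-diol
Conditions: DIBAL-H (3.5 equiv), CH2Cl2, −78 °C; aqueous work-up
Reagents that add atoms: none
Why: Reductive cleavage of the pivalate with DIBAL-H leaves both silyl ethers in place.

Step 21
Reactants: 33 6,12-diol
Product: 34 12-iodide
Conditions: I2, PPh3, imidazole, CH2Cl2, 0 °C
Reagents that add atoms: iodine, [I][I]
Why: The Appel-type iodination activates the unhindered primary O12 far faster than the equatorial secondary O6, which is crowded by C18.

Step 22
Reactants: 35 chloroprene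
Product: 36 2-(buta-1,3-dienyl)magnesium chloride
Conditions: Mg, ZnCl2 (cat.), THF, reflux
Reagents that add atoms: magnesium, [Mg]
Why: Zinc-chloride-promoted insertion of magnesium into the vinylic C–Cl bond of chloroprene is the known preparation of this Grignard reagent.

Step 23
Reactants: 34 12-iodide; 36 2-(buta-1,3-dienyl)magnesium chloride
Product: 37 13(16),14-diene 6-ol
Conditions: 36 (3 equiv), Li2CuCl4 (5 mol %), THF, −20 to 0 °C
Reagents that add atoms: none
Why: The copper-catalysed Kochi-type coupling of primary alkyl iodides with this Grignard reagent is a known route to 2-alkylbutadienes; one equivalent only deprotonates O6, and the masked O8 cannot displace iodide.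

Step 24
Reactants: 37 diene 6-ol
Product: 38 6-acetate
Conditions: Ac2O, DMAP, pyridine, rt
Reagents that add atoms: acetic anhydride, CC(=O)OC(C)=O
Why: DMAP-catalysed acylation meets only one free hydroxyl, O6, so no selectivity is required.

Step 25
Reactants: 38 6-acetate
Product: 39 target
Conditions: HF·pyridine, pyridine/THF, 0 °C to rt
Reagents that add atoms: none
Why: Buffered fluoride desilylation frees O8 and O18 together, and the non-basic medium should suppress acetyl migration from O6 to O18 and ionisation at C8.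

## Compound list

1 | 2,6-dimethylbenzoic acid | Cc1cccc(C)c1C(=O)O | starting material
2 | 2,6-dimethyl-3-nitrobenzoic acid | Cc1ccc([N+](=O)[O-])c(C)c1C(=O)O | intermediate
3 | 3-amino-2,6-dimethylbenzoic acid | Cc1ccc(N)c(C)c1C(=O)O | intermediate
4 | 3-carboxy-2,4-dimethylbenzenediazonium hydrogen sulfate | Cc1ccc([N+]#N)c(C)c1C(=O)O.OS(=O)(=O)[O-] | intermediate
5 | 3-hydroxy-2,6-dimethylbenzoic acid | Cc1ccc(O)c(C)c1C(=O)O | intermediate
6 | 3-(hydroxymethyl)-2,4-dimethylphenol | Cc1ccc(O)c(C)c1CO | intermediate
7 | 3-hydroxy-2,6-dimethylbenzaldehyde | Cc1ccc(O)c(C)c1C=O | intermediate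
8 | 3-(tert-butyldimethylsilyloxy)-2,6-dimethylbenzaldehyde | Cc1ccc(O[Si](C)(C)C(C)(C)C)c(C)c1C=O | intermediate
9 | allenylboronic acid pinacol ester | C=C=CB1OC(C)(C)C(C)(C)O1 | starting material
10 | O-pinacolboryl ether of 11 (6S) | Cc1ccc(O[Si](C)(C)C(C)(C)C)c(C)c1[C@@H](OB1OC(C)(C)C(C)(C)O1)CC#C | intermediate
11 | (S)-1-[3-(tert-butyldimethylsilyloxy)-2,6-dimethylphenyl]but-3-yn-1-ol | Cc1ccc(O[Si](C)(C)C(C)(C)C)c(C)c1[C@@H](O)CC#C | intermediate
12 | (S)-bis-TBS ether: aryl OTBS, benzylic OTBS, terminal alkyne | Cc1ccc(O[Si](C)(C)C(C)(C)C)c(C)c1[C@@H](O[Si](C)(C)C(C)(C)C)CC#C | intermediate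
13 | ethylene oxide | C1CO1 | starting material
14 | (E)-alkenyldimethylalane from 12 (Me on C8, Al on C9, C7 trans to Al) | Cc1ccc(O[Si](C)(C)C(C)(C)C)c(C)c1[C@@H](O[Si](C)(C)C(C)(C)C)C/C(C)=C/[Al](C)C | intermediate
15 | lithium (E)-alkenyl(butyl)dimethylalanate | Cc1ccc(O[Si](C)(C)C(C)(C)C)c(C)c1[C@@H](O[Si](C)(C)C(C)(C)C)C/C(C)=C/[Al-](C)(C)CCCC.[Li+] | intermediate
16 | (3E,6S)-6-(TBSO)-6-[3-(TBSO)-2,6-dimethylphenyl]-4-methylhex-3-en-1-ol | Cc1ccc(O[Si](C)(C)C(C)(C)C)c(C)c1[C@@H](O[Si](C)(C)C(C)(C)C)C/C(C)=C/CCO | intermediate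
17 | pivalate of 16 | Cc1ccc(O[Si](C)(C)C(C)(C)C)c(C)c1[C@@H](O[Si](C)(C)C(C)(C)C)C/C(C)=C/CCOC(=O)C(C)(C)C | intermediate
18 | (3E,6S)-6-(TBSO)-6-(3-hydroxy-2,6-dimethylphenyl)-4-methylhex-3-en-1-yl pivalate (key-step precursor) | Cc1ccc(O)c(C)c1[C@@H](O[Si](C)(C)C(C)(C)C)C/C(C)=C/CCOC(=O)C(C)(C)C | intermediate
19 | phenoxenium ion of 18, drawn with the charge on C10 | C[C+]1C=CC(=O)C(C)=C1[C@@H](O[Si](C)(C)C(C)(C)C)C/C(C)=C/CCOC(=O)C(C)(C)C | intermediate
20 | bicyclic C8 tertiary cation (C9–C10 formed) | CC(C)(C)C(=O)OCC[C@H]1[C@]2(C)C=CC(=O)C(C)=C2[C@@H](O[Si](C)(C)C(C)(C)C)C[C+]1C | intermediate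
21 | (6S,8S,9S,10S)-dienone: C3=O, C1=C2, C4=C5, 4-Me, 10-Me, axial 6-OTBS syn to C20, equatorial 8-OH, axial C17, equatorial C9–CH2CH2OPiv (key-step product) | CC(C)(C)C(=O)OCC[C@H]1[C@]2(C)C=CC(=O)C(C)=C2[C@@H](O[Si](C)(C)C(C)(C)C)C[C@]1(C)O | intermediate
22 | 8-O-TES ether of 21 | CC(C)(C)C(=O)OCC[C@H]1[C@]2(C)C=CC(=O)C(C)=C2[C@@H](O[Si](C)(C)C(C)(C)C)C[C@]1(C)O[Si](CC)(CC)CC | intermediate
23 | (6S,8S,9S,10S)-4-methyl-4-en-3-one, C1–C2 saturated | CC(C)(C)C(=O)OCC[C@H]1[C@]2(C)CCC(=O)C(C)=C2[C@@H](O[Si](C)(C)C(C)(C)C)C[C@]1(C)O[Si](CC)(CC)CC | intermediate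
24 | lithium 3,5-dien-3-olate (O6 lost) | CC(C)(C)C(=O)OCC[C@H]1[C@]2(C)CCC([O-])=C(C)C2=CC[C@]1(C)O[Si](CC)(CC)CC.[Li+] | intermediate
25 | (4S,8S,9S,10S)-4-hydroxymethyl-4-methyl-5-en-3-one, C18 anti to C20 | CC(C)(C)C(=O)OCC[C@H]1[C@]2(C)CCC(=O)[C@](C)(CO)C2=CC[C@]1(C)O[Si](CC)(CC)CC | intermediate
26 | 18-O-TBS ether of 25 | CC(C)(C)C(=O)OCC[C@H]1[C@]2(C)CCC(=O)[C@](C)(CO[Si](C)(C)C(C)(C)C)C2=CC[C@]1(C)O[Si](CC)(CC)CC | intermediate
27 | C3 tosylhydrazone of 26 | CC(C)(C)C(=O)OCC[C@H]1[C@]2(C)CCC(=NNS(=O)(=O)c3ccc(C)cc3)[C@](C)(CO[Si](C)(C)C(C)(C)C)C2=CC[C@]1(C)O[Si](CC)(CC)CC | intermediate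
28 | C3 tosylhydrazine (C3 configuration of no consequence) | CC(C)(C)C(=O)OCC[C@H]1[C@]2(C)CCC(NNS(=O)(=O)c3ccc(C)cc3)[C@](C)(CO[Si](C)(C)C(C)(C)C)C2=CC[C@]1(C)O[Si](CC)(CC)CC | intermediate
29 | C3 diazene (C3 configuration of no consequence) | CC(C)(C)C(=O)OCC[C@H]1[C@]2(C)CCC(N=N)[C@](C)(CO[Si](C)(C)C(C)(C)C)C2=CC[C@]1(C)O[Si](CC)(CC)CC | intermediate
30 | (4S,8S,9S,10S)-3-deoxy-5-ene: 18-OTBS, 8-OTES, 12-OPiv | CC(C)(C)C(=O)OCC[C@H]1[C@]2(C)CCC[C@](C)(CO[Si](C)(C)C(C)(C)C)C2=CC[C@]1(C)O[Si](CC)(CC)CC | intermediate
31 | C6 alkylborane, H5 and boron on the face opposite C20 | CC(C)(C)C(=O)OCC[C@H]1[C@]2(C)CCC[C@](C)(CO[Si](C)(C)C(C)(C)C)[C@H]2[C@H](B)C[C@]1(C)O[Si](CC)(CC)CC | intermediate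
32 | (4S,5S,6R,8S,9S,10R)-trans-decalin 6-ol (equatorial OH): 18-OTBS, 8-OTES, 12-OPiv | CC(C)(C)C(=O)OCC[C@H]1[C@]2(C)CCC[C@](C)(CO[Si](C)(C)C(C)(C)C)[C@H]2[C@H](O)C[C@]1(C)O[Si](CC)(CC)CC | intermediate
33 | 6,12-diol | OCC[C@H]1[C@]2(C)CCC[C@](C)(CO[Si](C)(C)C(C)(C)C)[C@H]2[C@H](O)C[C@]1(C)O[Si](CC)(CC)CC | intermediate
34 | 12-iodide, 6-OH free | ICC[C@H]1[C@]2(C)CCC[C@](C)(CO[Si](C)(C)C(C)(C)C)[C@H]2[C@H](O)C[C@]1(C)O[Si](CC)(CC)CC | intermediate
35 | chloroprene (2-chlorobuta-1,3-diene) | C=CC(Cl)=C | starting material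
36 | 2-(buta-1,3-dienyl)magnesium chloride | C=CC(=C)[Mg]Cl | intermediate
37 | 13(16),14-diene 6-ol: 18-OTBS, 8-OTES | C=CC(=C)CC[C@H]1[C@]2(C)CCC[C@](C)(CO[Si](C)(C)C(C)(C)C)[C@H]2[C@H](O)C[C@]1(C)O[Si](CC)(CC)CC | intermediate
38 | 6-acetate of 37 | C=CC(=C)CC[C@H]1[C@]2(C)CCC[C@](C)(CO[Si](C)(C)C(C)(C)C)[C@H]2[C@H](OC(C)=O)C[C@]1(C)O[Si](CC)(CC)CC | intermediate
39 | (4S,5S,6R,8S,9S,10R)-6-acetoxy-8,18-dihydroxylabda-13(16),14-diene (ent-labdane series) | C=CC(=C)CC[C@H]1[C@]2(C)CCC[C@](C)(CO)[C@H]2[C@H](OC(C)=O)C[C@]1(C)O | target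

## Step count and risks

Total step count: 25. Longest linear sequence: 24 steps (steps 1–21 and 23–25; step 22 is a one-step side branch).

**Step 15.**
- What may go wrong: protonation at C5 ahead of loss of the silanolate, electron transfer to the pivalate, attack of formaldehyde at C6 instead of C4, or retro-aldol loss of formaldehyde on warming.
- Fallback: it sets out from 23 and returns at 25, and uses known operations only.
- SmI2 in THF/MeOH at −78 °C cleaves the γ-siloxy group as a vinylogous α-oxygenated ketone and tolerates the ester. Brief treatment with DBU then gives the conjugated 6-deoxy enone F1.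
- The thermodynamic dienolate of F1 (t-BuOK, t-BuOH/THF) is alkylated at C4 with benzyl chloromethyl ether. This is the classical deconjugative alkylation of 4-methyl-4-en-3-ones, again from the face opposite C20, and gives the benzyloxymethyl ketone F2.
- Hydrogenolysis (H2, Pd(OH)2/C, EtOAc) frees the alcohol 25. The C5=C6 bond, set between two quaternary carbons, should stay.

**Step 12.**
- What may go wrong: poor facial selectivity at C10 (the axial silyl ether also meets C17 and C20 as the chair forms), ring closure at the ortho carbon C4, interception of the phenoxenium ion by water before the alkene arrives, or proton loss or solvent capture at C8.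
- Fallback: it sets out from 17 and returns at 21, and reverses the polarity of the same C9–C10 closure.
- Shi epoxidation of 17 (Oxone, enantiomeric L-series fructose-type ketone) gives the (8S,9S)-epoxide F3, so that C8 and C9 are set by the reagent. KHF2 in MeOH then frees the epoxy phenol F4.
- The potassium phenolate of F4 (t-BuOK, t-BuOH, warm) is alkylated at its para carbon C10 by C9 of the epoxide, with inversion at C9 (alkylative dearomatization). O8 is released directly on C8 and the product is 21.

**Step 18.**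
- What may go wrong: slow hydride delivery to a C=N bond next to quaternary C4, with elimination to an alkene taking over.
- Fallback: it sets out from 26 and returns at 30.
- KHMDS and PhNTf2 (THF, −78 °C) give the C2=C3 enol triflate F5; only one enolate is possible because C4 is quaternary.
- Pd(OAc)2, PPh3, HCO2H and Bu3N (DMF, 60 °C) replace the triflate by hydrogen to give the 2,5-diene F6.
- H2 with RhCl(PPh3)3 saturates only the disubstituted C2=C3 bond and gives 30.

## Further compounds

F1 | step 15 | 6-deoxy-4-methyl-4-en-3-one (8-OTES, 12-OPiv) | CC(C)(C)C(=O)OCC[C@H]1[C@]2(C)CCC(=O)C(C)=C2CC[C@]1(C)O[Si](CC)(CC)CC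
F2 | step 15 | (4S)-4-benzyloxymethyl-4-methyl-5-en-3-one | CC(C)(C)C(=O)OCC[C@H]1[C@]2(C)CCC(=O)[C@](C)(COCc3ccccc3)C2=CC[C@]1(C)O[Si](CC)(CC)CC
F3 | step 12 | (6S,8S,9S)-8,9-epoxide of 17 | Cc1ccc(O[Si](C)(C)C(C)(C)C)c(C)c1[C@@H](O[Si](C)(C)C(C)(C)C)C[C@]1(C)O[C@H]1CCOC(=O)C(C)(C)C
F4 | step 12 | (6S,8S,9S)-epoxy phenol | Cc1ccc(O)c(C)c1[C@@H](O[Si](C)(C)C(C)(C)C)C[C@]1(C)O[C@H]1CCOC(=O)C(C)(C)C
F5 | step 18 | C2=C3 enol triflate of 26 | CC(C)(C)C(=O)OCC[C@H]1[C@]2(C)CC=C(OS(=O)(=O)C(F)(F)F)[C@](C)(CO[Si](C)(C)C(C)(C)C)C2=CC[C@]1(C)O[Si](CC)(CC)CC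
F6 | step 18 | 2,5-diene | CC(C)(C)C(=O)OCC[C@H]1[C@]2(C)CC=C[C@](C)(CO[Si](C)(C)C(C)(C)C)C2=CC[C@]1(C)O[Si](CC)(CC)CC
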